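## Structural features

The target is a 5,7-dihydroxyisoflavone: a phloroglucinol-type ring A is fused to the γ-pyrone ring C, whose C3 carries ring B. Ring B is a 1,2,3,4-tetrasubstituted benzene (C1' to the chromone, C2' ether oxygen, C3' benzylic CH2, C4' free hydroxyl). Its C2'–O and C3'–CH2 positions are bridged by ring D, a 3-hydroxy-2,2-dimethyl-dihydropyran. There is one stereocentre, the (R)-carbinol carbon of ring D; it has no stereogenic neighbour and sits between the quaternary CMe2 carbon and the benzylic CH2. Fragile points are this β-aryloxy secondary alcohol (strong acid can ionise it, leading to dehydration or ring contraction through the ring oxygen), the C2=C3 enone of ring C (strong base, nucleophiles, over-reduction) and the oxidisable free polyphenol. The real difficulty is twofold: four contiguous substituents on ring B with ring D closed onto C3' and nowhere else, and absolute configuration at an isolated carbinol. The key step exploits the fact that C3' is the only unsubstituted carbon ortho to the C2' oxygen and lies between two donor oxygens, so an electrophilic carbon tethered through O–CMe2–C(=O) can only reach it by closing six-membered ring D. The carbinol is then first formed as a ketone flanked by CMe2 and CH2, a size contrast that an enantioselective reduction can use.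

## Logic of the disconnections

16 from 15: only the O–acetyl bond at the carbinol is cut. The alcohol has to be masked while ring C is made, and an acetate can be removed last by methanolysis. There is no skeletal gain; the forward step must leave ring C closed.

15 from 14: ring C is cut at O1–C2 and C2–C3, which removes the one-carbon unit C2. This leaves a ketone whose methylene is activated by an aryl group and an aryl ketone. The forward step must formylate that carbon and cyclise onto an ortho hydroxyl of ring A; the symmetry of ring A makes both ortho hydroxyls equivalent.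

14 from 12 and 13: the bond between the ketone carbon and ring A (C4–C4a) is cut. Ring A becomes commercial 13 and the rest is an arylacetic acid. The forward step is a C-acylation that must spare ring D. For that reason the acid and phenol of 12 are free (free phenols are tolerated, whereas benzyl ethers are unsafe in hot BF3·OEt2) and the alcohol is an acetate (a free alcohol would be esterified by the acid).

12 from 10 through 11: only protecting-group bonds are cut (two O–benzyl bonds, one O–acetyl bond). Using benzyl for both the ester and the phenol lets one neutral hydrogenolysis expose exactly the two groups needed in 12 and leave the acetate. The forward demand is acetylation of a hindered secondary alcohol.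

10 from 9: the C–H bond at the carbinol is cut, so the stereocentre is traced to a prochiral ketone. Everything earlier is then free of stereochemistry. The forward step needs reagent-controlled facial selectivity, which relies on the CMe2 versus CH2 size difference.

9 from 8: the benzylic CH2–C3' bond of ring D is cut, opening ring D to an aryl ether that carries a diazoketone. One ring and one skeletal bond are removed, and ring B becomes a simple 1,2,4-trisubstituted benzene. The forward step must direct a carbenoid to the one free ortho carbon and away from all other π and C–H bonds.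

8 from 6 through 7: the bond between the ketone carbon and the diazo-bearing carbon is cut, which is a one-carbon extension of a carboxylic acid. The forward step needs activation of a hindered acid (it has no α-hydrogen, so no ketene can form) and a diazomethane equivalent that is not explosive.

6 from 3 and 4 through 5: the aryl O–CMe2 bond is cut, together with the allyl ester bond. This gives a phenol and a commercial bromo ester. The forward step is a substitution at a tertiary α-carbon, and the new ester must be removable without acid or base next to a benzyl ester, hence allyl.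

3 from 1 through 2: the two O–benzyl bonds are cut, reaching the commercial acid. The forward step must benzylate the carboxylate and the C4 phenol and leave the C2 phenol free.

## Other disconnections considered

Alternative 1: The cut goes through ring A at the C4a–C5 bond, so the trihydroxybenzoyl unit is unravelled to a polyketone stored as a pyrone. The product of the forward key step would be 2-[(3R)-3,5-bis(benzyloxy)-2,2-dimethylchroman-8-yl]-1-(2,4,6-trihydroxyphenyl)ethanone A1. It would come from 6-{3-[(3R)-3,5-bis(benzyloxy)-2,2-dimethylchroman-8-yl]-2-oxopropyl}-4-hydroxy-2H-pyran-2-one A2. Mg(OMe)2 in methanol would open the lactone to a 3,5,7-triketo ester, hold it as a magnesium chelate, and let the C6 carbanion condense on the ester carbon in the Claisen mode.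
- In its favour: ring A forms under mild base, so the chroman never meets a hot Lewis acid. On this point the alternative is better than the chosen plan, whose step 9 is its harshest. A1 has the same ketone–CH2 connectivity as 14, so from there on the two plans are equal, and one hydrogenolysis would finish.
- Against it: ring A is available as 13, so building it costs steps. A2 requires C-acylation of a hydroxypyrone dianion by an arylacetyl donor whose benzylic protons invite proton transfer. The cyclisation can also take the aldol mode to a resorcylate. The alternative does nothing for ring D or the stereocentre, so the chroman half of A2 would still need a sequence like steps 1 to 6, plus benzylation of a hindered alcohol.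
- Comparison: on structure, both reach the same deoxybenzoin type (equal). On mechanism, a chelate-controlled condensation with a mode question stands against acylation of a symmetric arene with no regiochemical question. On step economy, the chosen plan should be three to four steps shorter.

Alternative 2: Ring D is cut at three bonds (C2'–O, C3'–CH and O–CMe2), leaving an aryne across C2'/C3' and a four-carbon enal. The product would be 8-(1,3-dioxolan-2-yl)-5-(methoxymethoxy)-2,2-dimethyl-2H-chromene A3. CsF would release the aryne from 6-(1,3-dioxolan-2-yl)-3-(methoxymethoxy)-2-(trimethylsilyl)phenyl trifluoromethanesulfonate A4. The carbonyl oxygen of 3-methylbut-2-enal A5 would add to the aryne carbon remote from the alkoxy group, the benzoxete would open to an ortho-quinone methide, and oxa-6π closure would give A3.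
- In its favour: three bonds and the whole of ring D in one step from a commodity aldehyde, which is better than the chosen key step in bonds per step. No diazo compound is used, which is better on hazard. A3 is a 2,2-dimethylchromene, a substrate class for which (salen)MnCl-catalysed epoxidation is very reliable, so on enantiocontrol the alternative is at least the equal of the ketone reduction.
- Against it: A3 is achiral and at the wrong oxidation level, so the (R)-carbinol needs an epoxidation and a regioselective benzylic C–O reduction where step 6 needs one operation. A4 is a tetrasubstituted arene needing about five steps. Oxygen must attack the aryne carbon next to the bulky dioxolanyl group. The C1' substituent is a masked aldehyde, so the isoflavone would have to come from a chalcone and an oxidative aryl shift (Tl(NO3)3 or a hypervalent iodine reagent), which is hard to reconcile with an electron-rich ring B.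
- Comparison: on structure, the chosen plan carries the C1' side chain at the oxidation level ring C needs. On mechanism, regiochemistry here rests on aryne polarisation, whereas in the chosen plan it is enforced by there being one free ortho carbon. On step economy, the alternative is longer by several steps.

Alternative 3: Ring B itself is cut at C1'–C2', C2'–C3' and C4'–C5'. The product would be 5,7-bis(benzyloxy)-3-[2-hydroxy-3-(3-methylbut-2-enyl)-4-(triisopropylsilyloxy)phenyl]chromen-4-one A6. Light or heat would convert (E)-4-[5,7-bis(benzyloxy)-4-oxo-4H-chromen-3-yl]-1-diazobut-3-en-2-one A7 by Wolff rearrangement into a vinylketene. This would add triisopropyl[(5-methylhex-4-en-1-yn-1-yl)oxy]silane A8 by [2+2] addition; 4π opening, 6π closure and tautomerisation would give A6.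
- In its favour: it is convergent, and every substituent of ring B is placed by the mechanism. No choice between two similar phenols is needed, which is better than the chosen plan, where step 1 depends on such a choice. The C2' hydroxyl emerges free and the C4' oxygen silylated. Ring D could then follow from an enantioselective epoxidation of the prenyl group and 6-endo closure.
- Against it: A7 and A8 each need several steps, and A8 is a moisture-sensitive ynol silyl ether. The chromone is itself photoactive and electrophilic. A diazo compound is still needed (equal on hazard). After A6 at least four operations remain, and the epoxide must open in the 6-endo and not the 5-exo sense.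
- Comparison: on structure, the alternative is more convergent (better). On mechanism, four consecutive pericyclic events each carry a regiochemical demand, against one bond formed at the only available carbon. On step economy, the total count should be higher and the longest linear sequence comparable.

Key step: step 5

Remark on the chemistry: both esters are spectators, so the acetic acid side chain is carried as a benzyl ester and the hindered acid as an allyl ester; the key step forms the same bond and ring on the same skeleton.

Step 1
Reactants: 1 2-(2,4-dihydroxyphenyl)acetic acid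
Product: 3 benzyl 2-[4-(benzyloxy)-2-hydroxyphenyl]acetate, via benzyl 2-(2,4-dihydroxyphenyl)acetate 2 (not isolated)
Conditions: BnBr (1.05 equiv), KHCO3, DMF, rt; then K2CO3 (1.1 equiv), BnBr (1.0 equiv), 0 °C to rt
Reagents that add atoms: benzyl bromide, BrCc1ccccc1
Why: Carboxylate O-alkylation under KHCO3 leaves the phenols untouched; the following Williamson benzylation, held to one equivalent, should take the unhindered C4 phenol in preference to the C2 phenol, which is shielded by the ortho CH2CO2Bn group and hydrogen-bonded to its carbonyl.

Step 2
Reactants: 3 benzyl 2-[4-(benzyloxy)-2-hydroxyphenyl]acetate; 4 allyl 2-bromo-2-methylpropanoate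
Product: 5 allyl 2-{5-(benzyloxy)-2-[2-(benzyloxy)-2-oxoethyl]phenoxy}-2-methylpropanoate
Conditions: 4 (2.5 equiv), Cs2CO3 (2.5 equiv), DMF, 50 °C
Reagents that add atoms: none
Why: Williamson etherification of the caesium phenoxide with a tertiary α-bromo ester, the standard way to 2-aryloxy-2-methylpropanoates; the adjacent carbonyl activates the α-carbon and excess 4 offsets loss by E2 elimination.

Step 3
Reactants: 5 allyl 2-{5-(benzyloxy)-2-[2-(benzyloxy)-2-oxoethyl]phenoxy}-2-methylpropanoate
Product: 6 2-{5-(benzyloxy)-2-[2-(benzyloxy)-2-oxoethyl]phenoxy}-2-methylpropanoic acid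
Conditions: Pd(PPh3)4 (2 mol%), morpholine (5 equiv), THF, rt; 1 M HCl wash
Reagents that add atoms: none
Why: Tsuji–Trost deallylation: zerovalent palladium ionises the allyl ester to a π-allyl complex that morpholine captures; the benzyl ester and benzyl ether are inert, and no acid reaches the electron-rich ring.

Step 4
Reactants: 6 2-{5-(benzyloxy)-2-[2-(benzyloxy)-2-oxoethyl]phenoxy}-2-methylpropanoic acid
Product: 8 benzyl 2-{4-(benzyloxy)-2-[(4-diazo-2-methyl-3-oxobutan-2-yl)oxy]phenyl}acetate, via acid chloride 7 (not isolated)
Conditions: (COCl)2 (1.3 equiv), DMF (cat.), CH2Cl2, 0 °C to rt; evaporate; Me3SiCHN2 (2 equiv), MeCN/THF, 0 °C to rt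
Reagents that add atoms: (trimethylsilyl)diazomethane, C[Si](C)(C)C=[N+]=[N-]
Why: Acylation of a diazoalkane by an acid chloride (first stage of the Arndt–Eistert sequence), with Me3SiCHN2 as a non-explosive stand-in for diazomethane; the acid chloride has no α-hydrogen, so ketene formation is excluded, and the silyl group leaves as Me3SiCl.

Step 5
Reactants: 8 benzyl 2-{4-(benzyloxy)-2-[(4-diazo-2-methyl-3-oxobutan-2-yl)oxy]phenyl}acetate
Product: 9 benzyl 2-[5-(benzyloxy)-2,2-dimethyl-3-oxochroman-8-yl]acetate
Conditions: Rh2(OAc)4 (1 mol%), CH2Cl2 (0.01 M), rt, slow addition of 8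
Reagents that add atoms: none
Why: Rh2(OAc)4 (divalent rhodium) decomposes 8 with loss of N2 to an electrophilic rhodium carbenoid. The arene carbon between the tether oxygen and the benzyloxy group (C3' of ring B) attacks the carbenoid carbon in a Friedel–Crafts-like addition, and proton transfer from the arenium/rhodium-enolate zwitterion restores aromaticity and leaves the benzylic CH2 next to the ketone. The closest known reaction type is the dirhodium-carboxylate-catalysed cyclisation of 1-diazo-3-aryloxypropan-2-ones to chroman-3-ones, a formal aromatic C–H insertion. Ring D closes as a six-membered ring by attack of an ortho ring carbon on the terminal carbon of the O–CMe2–C(=O) tether, the only ring size this tether allows. No stereocentre is formed. The step needs arene substitution to beat cyclopropanation with Buchner ring expansion, insertion into benzylic C–H bonds and carbenoid dimerisation. The substrate secures this because the reacting carbon is the only free ortho position and is activated by two flanking oxygens, the gem-dimethyl group has no migratable hydrogen and folds the tether toward the ring, and the other C–H bonds are reachable only through seven-membered or larger transition states; slow addition at high dilution suppresses dimerisation.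

Step 6
Reactants: 9 benzyl 2-[5-(benzyloxy)-2,2-dimethyl-3-oxochroman-8-yl]acetate
Product: 10 benzyl 2-[(3R)-5-(benzyloxy)-3-hydroxy-2,2-dimethylchroman-8-yl]acetate
Conditions: (S)-2-methyl-CBS-oxazaborolidine (0.2 equiv), BH3·SMe2 (0.7 equiv), THF, −20 °C; MeOH quench
Reagents that add atoms: none
Why: Corey–Bakshi–Shibata reduction: the ketone binds the catalyst boron anti to its larger flank (the quaternary CMe2–O carbon) and hydride is delivered to one face; since OH > CMe2 > CH2 in priority, as OH > aryl > methyl in the aryl methyl ketone series, the (S)-catalyst should give the (R)-alcohol, and the ester is not reduced at this temperature.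

Step 7
Reactants: 10 benzyl 2-[(3R)-5-(benzyloxy)-3-hydroxy-2,2-dimethylchroman-8-yl]acetate
Product: 11 benzyl 2-[(3R)-3-acetoxy-5-(benzyloxy)-2,2-dimethylchroman-8-yl]acetate
Conditions: Ac2O (1.5 equiv), pyridine, DMAP (0.1 equiv), CH2Cl2, rt
Reagents that add atoms: acetic anhydride, CC(=O)OC(C)=O
Why: DMAP-catalysed acylation of the only free hydroxyl; the C–O bond at the stereocentre is not touched, so the configuration is retained.

Step 8
Reactants: 11 benzyl 2-[(3R)-3-acetoxy-5-(benzyloxy)-2,2-dimethylchroman-8-yl]acetate
Product: 12 2-[(3R)-3-acetoxy-5-hydroxy-2,2-dimethylchroman-8-yl]acetic acid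
Conditions: H2 (1 atm), 10% Pd/C, EtOAc/EtOH, rt
Reagents that add atoms: none
Why: Hydrogenolysis cleaves the benzyl ester and the benzyl aryl ether in one neutral operation; the acetate, the chroman ring and the stereocentre are inert.

Step 9
Reactants: 12 2-[(3R)-3-acetoxy-5-hydroxy-2,2-dimethylchroman-8-yl]acetic acid; 13 phloroglucinol
Product: 15 (3R)-8-(5,7-dihydroxy-4-oxo-4H-chromen-3-yl)-5-hydroxy-2,2-dimethylchroman-3-yl acetate, via deoxybenzoin 14 (not isolated)
Conditions: 13 (1.5 equiv), BF3·OEt2 (neat), 70 °C; then DMF, MsCl (3 equiv), 50 °C; aq. NaOAc
Reagents that add atoms: N,N-dimethylformamide, CN(C)C=O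
Why: BF3-promoted Friedel–Crafts C-acylation of the symmetric, highly nucleophilic 13 by the free acid gives the 2,4,6-trihydroxyphenyl ketone; the Vilsmeier-type reagent from DMF/MsCl then formylates its activated methylene and an ortho hydroxyl closes ring C with loss of Me2NH, the established one-pot route to polyhydroxyisoflavones that tolerates free phenols.

Step 10
Reactants: 15 (3R)-8-(5,7-dihydroxy-4-oxo-4H-chromen-3-yl)-5-hydroxy-2,2-dimethylchroman-3-yl acetate
Product: 16 3-[(3R)-3,5-dihydroxy-2,2-dimethylchroman-8-yl]-5,7-dihydroxy-4H-chromen-4-one
Conditions: K2CO3 (4 equiv), MeOH, rt; then dilute HCl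
Reagents that add atoms: none
Why: Base-mediated transesterification removes the acetate by acyl–oxygen cleavage, so the stereocentre is untouched; the chromone, present as its phenoxide, is deactivated toward methoxide attack at C2.

Compound list

1 | 2-(2,4-dihydroxyphenyl)acetic acid | OC(=O)Cc1ccc(O)cc1O | starting material
2 | benzyl 2-(2,4-dihydroxyphenyl)acetate | O=C(Cc1ccc(O)cc1O)OCc1ccccc1 | intermediate
3 | benzyl 2-[4-(benzyloxy)-2-hydroxyphenyl]acetate | O=C(Cc1ccc(OCc2ccccc2)cc1O)OCc1ccccc1 | intermediate
4 | allyl 2-bromo-2-methylpropanoate | C=CCOC(=O)C(C)(C)Br | starting material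
5 | allyl 2-{5-(benzyloxy)-2-[2-(benzyloxy)-2-oxoethyl]phenoxy}-2-methylpropanoate | O=C(Cc1ccc(OCc2ccccc2)cc1OC(C)(C)C(=O)OCC=C)OCc1ccccc1 | intermediate
6 | 2-{5-(benzyloxy)-2-[2-(benzyloxy)-2-oxoethyl]phenoxy}-2-methylpropanoic acid | O=C(Cc1ccc(OCc2ccccc2)cc1OC(C)(C)C(=O)O)OCc1ccccc1 | intermediate
7 | benzyl 2-{4-(benzyloxy)-2-[(1-chloro-2-methyl-1-oxopropan-2-yl)oxy]phenyl}acetate | O=C(Cc1ccc(OCc2ccccc2)cc1OC(C)(C)C(=O)Cl)OCc1ccccc1 | intermediate
8 | benzyl 2-{4-(benzyloxy)-2-[(4-diazo-2-methyl-3-oxobutan-2-yl)oxy]phenyl}acetate | O=C(Cc1ccc(OCc2ccccc2)cc1OC(C)(C)C(=O)C=[N+]=[N-])OCc1ccccc1 | intermediate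
9 | benzyl 2-[5-(benzyloxy)-2,2-dimethyl-3-oxochroman-8-yl]acetate | O=C(Cc1ccc(OCc2ccccc2)c2c1OC(C)(C)C(=O)C2)OCc1ccccc1 | intermediate
10 | benzyl 2-[(3R)-5-(benzyloxy)-3-hydroxy-2,2-dimethylchroman-8-yl]acetate | O=C(Cc1ccc(OCc2ccccc2)c2c1OC(C)(C)[C@H](O)C2)OCc1ccccc1 | intermediate
11 | benzyl 2-[(3R)-3-acetoxy-5-(benzyloxy)-2,2-dimethylchroman-8-yl]acetate | O=C(Cc1ccc(OCc2ccccc2)c2c1OC(C)(C)[C@H](OC(C)=O)C2)OCc1ccccc1 | intermediate
12 | 2-[(3R)-3-acetoxy-5-hydroxy-2,2-dimethylchroman-8-yl]acetic acid | OC(=O)Cc1ccc(O)c2c1OC(C)(C)[C@H](OC(C)=O)C2 | intermediate
13 | phloroglucinol (benzene-1,3,5-triol) | Oc1cc(O)cc(O)c1 | starting material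
14 | (3R)-5-hydroxy-2,2-dimethyl-8-[2-oxo-2-(2,4,6-trihydroxyphenyl)ethyl]chroman-3-yl acetate | O=C(Cc1ccc(O)c2c1OC(C)(C)[C@H](OC(C)=O)C2)c1c(O)cc(O)cc1O | intermediate
15 | (3R)-8-(5,7-dihydroxy-4-oxo-4H-chromen-3-yl)-5-hydroxy-2,2-dimethylchroman-3-yl acetate | CC1(C)Oc2c(-c3coc4cc(O)cc(O)c4c3=O)ccc(O)c2C[C@H]1OC(C)=O | intermediate
16 | 3-[(3R)-3,5-dihydroxy-2,2-dimethylchroman-8-yl]-5,7-dihydroxy-4H-chromen-4-one | CC1(C)Oc2c(-c3coc4cc(O)cc(O)c4c3=O)ccc(O)c2C[C@H]1O | target

Total step count: 10. Longest linear sequence: 10 steps from 1 (4 and 13 are purchased).

Least certain steps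

Step 5 (key step). The carbenoid may be diverted into arene cyclopropanation with Buchner ring expansion, or into dimerisation, because the reacting carbon, although the most electron-rich, is flanked on both sides. A cycloheptatriene by-product should isomerise to 9 on brief TFA treatment. The fallback sets out from 3 and returns at 9 without any diazo compound. O-Alkylation of 3 with 3-chloro-3-methylbut-1-yne (CuCl2·2H2O cat., DBU, MeCN, 0 °C) should give benzyl 2-[4-(benzyloxy)-2-(2-methylbut-3-yn-2-yloxy)phenyl]acetate F1. Oxidation of its terminal alkyne by a pyridine N-oxide under Ph3PAuNTf2 catalysis (monovalent gold) generates an α-oxo gold carbenoid, which is expected to substitute the same ortho carbon and give 9; the N-oxide is present from the start so that oxidation outruns hydroarylation.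

Step 1. Site discrimination between the two phenols may be incomplete, with over-benzylation or benzylation at the C2 oxygen, because the preference rests only on sterics and a weak hydrogen bond. The fallback sets out from 1 and returns at 3. Acid-catalysed lactonisation (TsOH cat., toluene, reflux, water removal) ties the C2 oxygen and the acid together as 6-hydroxybenzofuran-2(3H)-one F2. Mitsunobu etherification of the one remaining phenol (BnOH, PPh3, DIAD, THF) gives 6-(benzyloxy)benzofuran-2(3H)-one F3. Alcoholysis of this aryl lactone in benzyl alcohol with catalytic K2CO3 opens it to 3.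

Step 2. Substitution at the tertiary carbon may be slow, with E2 consumption of 4 and, over a long reaction time, attack of the phenoxide on its neighbouring ester (closure to a benzofuranone and C-alkylation). The fallback sets out from 3 and returns at 6, replacing steps 2 and 3. A Bargellini reaction (CHCl3, acetone, powdered NaOH, 0 °C to rt) lets the phenoxide open a highly reactive gem-dichloroepoxide at low temperature and also saponifies the benzyl ester, giving 2-[5-(benzyloxy)-2-(carboxymethyl)phenoxy]-2-methylpropanoic acid F4. Fischer esterification with benzyl alcohol (TsOH cat., toluene, 60 °C) should select the unhindered arylacetic acid over the α,α-disubstituted acid and give 6.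

Step 6. Facial selectivity may be insufficient if the benzylic CH2 flank is not read as clearly smaller than the CMe2 flank, or may be eroded by uncatalysed borane reduction. The fallback sets out from 9 and returns at 11, replacing steps 6 and 7. NaBH4 (EtOH/THF, 0 °C) gives racemic benzyl 2-[5-(benzyloxy)-3-hydroxy-2,2-dimethylchroman-8-yl]acetate F5. Transesterification with vinyl acetate catalysed by Pseudomonas cepacia lipase (tBuOMe, 35 °C) is expected, from the usual enantiopreference of lipases for secondary alcohols, to acetylate the (R)-enantiomer to 11. It would leave benzyl 2-[(3S)-5-(benzyloxy)-3-hydroxy-2,2-dimethylchroman-8-yl]acetate F6, which is oxidised back to 9 with Dess–Martin periodinane and recycled.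

Step 9. Three processes threaten this step: ionisation at the acetoxy-bearing carbon in hot BF3·OEt2 (dehydration, or ring contraction through the ring oxygen), self-acylation of the electron-rich ring of 12 in competition with 13, and ring formylation in the Vilsmeier stage. The fallback sets out from 12 and returns at 14. Mixed-anhydride Friedel–Crafts acylation of commercial 1,3,5-tris(benzyloxy)benzene with 12 (TFAA, CH2Cl2, 0 °C to rt, no Lewis acid; NaHCO3/MeOH work-up to cleave the transient aryl trifluoroacetate) should give (3R)-5-hydroxy-2,2-dimethyl-8-{2-oxo-2-[2,4,6-tris(benzyloxy)phenyl]ethyl}chroman-3-yl acetate F7. Hydrogenolysis (H2, Pd/C) then gives 14, which is closed to 15 under the second-stage conditions of step 9 at room temperature.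

Further compounds

F1 | step 5 | benzyl 2-[4-(benzyloxy)-2-(2-methylbut-3-yn-2-yloxy)phenyl]acetate | O=C(Cc1ccc(OCc2ccccc2)cc1OC(C)(C)C#C)OCc1ccccc1
F2 | step 1 | 6-hydroxybenzofuran-2(3H)-one | O=C1Cc2ccc(O)cc2O1
F3 | step 1 | 6-(benzyloxy)benzofuran-2(3H)-one | O=C1Cc2ccc(OCc3ccccc3)cc2O1
F4 | step 2 | 2-[5-(benzyloxy)-2-(carboxymethyl)phenoxy]-2-methylpropanoic acid | OC(=O)Cc1ccc(OCc2ccccc2)cc1OC(C)(C)C(=O)O
F5 | step 6 | racemic benzyl 2-[5-(benzyloxy)-3-hydroxy-2,2-dimethylchroman-8-yl]acetate | O=C(Cc1ccc(OCc2ccccc2)c2c1OC(C)(C)C(O)C2)OCc1ccccc1
F6 | step 6 | benzyl 2-[(3S)-5-(benzyloxy)-3-hydroxy-2,2-dimethylchroman-8-yl]acetate | O=C(Cc1ccc(OCc2ccccc2)c2c1OC(C)(C)[C@@H](O)C2)OCc1ccccc1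
F7 | step 9 | (3R)-5-hydroxy-2,2-dimethyl-8-{2-oxo-2-[2,4,6-tris(benzyloxy)phenyl]ethyl}chroman-3-yl acetate | O=C(Cc1ccc(O)c2c1OC(C)(C)[C@H](OC(C)=O)C2)c1c(OCc2ccccc2)cc(OCc2ccccc2)cc1OCc1ccccc1
A1 | alternative 1 | 2-[(3R)-3,5-bis(benzyloxy)-2,2-dimethylchroman-8-yl]-1-(2,4,6-trihydroxyphenyl)ethanone | O=C(Cc1ccc(OCc2ccccc2)c2c1OC(C)(C)[C@H](OCc1ccccc1)C2)c1c(O)cc(O)cc1O
A2 | alternative 1 | 6-{3-[(3R)-3,5-bis(benzyloxy)-2,2-dimethylchroman-8-yl]-2-oxopropyl}-4-hydroxy-2H-pyran-2-one | O=C(Cc1ccc(OCc2ccccc2)c2c1OC(C)(C)[C@H](OCc1ccccc1)C2)Cc1cc(O)cc(=O)o1
A3 | alternative 2 | 8-(1,3-dioxolan-2-yl)-5-(methoxymethoxy)-2,2-dimethyl-2H-chromene | CC1(C)C=Cc2c(OCOC)ccc(C3OCCO3)c2O1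
A4 | alternative 2 | 6-(1,3-dioxolan-2-yl)-3-(methoxymethoxy)-2-(trimethylsilyl)phenyl trifluoromethanesulfonate | COCOc1ccc(C2OCCO2)c(OS(=O)(=O)C(F)(F)F)c1[Si](C)(C)C
A5 | alternative 2 | 3-methylbut-2-enal | CC(C)=CC=O
A6 | alternative 3 | 5,7-bis(benzyloxy)-3-[2-hydroxy-3-(3-methylbut-2-enyl)-4-(triisopropylsilyloxy)phenyl]chromen-4-one | CC(C)=CCc1c(O[Si](C(C)C)(C(C)C)C(C)C)ccc(-c2coc3cc(OCc4ccccc4)cc(OCc4ccccc4)c3c2=O)c1O
A7 | alternative 3 | (E)-4-[5,7-bis(benzyloxy)-4-oxo-4H-chromen-3-yl]-1-diazobut-3-en-2-one | [N-]=[N+]=CC(=O)/C=C/c1coc2cc(OCc3ccccc3)cc(OCc3ccccc3)c2c1=O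
A8 | alternative 3 | triisopropyl[(5-methylhex-4-en-1-yn-1-yl)oxy]silane | CC(C)=CCC#CO[Si](C(C)C)(C(C)C)C(C)C
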